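The plan rests on opening ring C of the bicyclo[3.2.1]octane (rings C and D) at C9–C11 and C12–C13, which releases C11–C12 as a silyl vinyl ether. It exploits two features: C9 lies β to the C7 carbonyl of the ring B lactone, and C13 lies next to C16. A C8=C9 lactone therefore accepts nucleophilic radicals at C9, and a C16 ketone makes a C13 radical electrophilic. In one operation a bromo ketone hanging from the spiro-lactone adds to the vinyl ether, and the resulting α-silyloxy radical closes ring C. The precursor is the ring A/B spiro-lactone carrying a 2-bromo-3-oxobutyl chain on C8; ring D follows by oxidative enolate coupling.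

Key step: step 13

Atom numbers C1 to C20 follow the ent-kaurane numbering of the target.
The diol used in step 1 has to deliver the (R)-configured quaternary carbon C4. Both enantiomers are commercial.

Step 1
Reactants: 1 methacrolein; 2 (E)-1-(dimethylamino)-3-(tert-butyldimethylsilyloxy)buta-1,3-diene
Product: 3 endo adduct (1R,2S)-4-(tert-butyldimethylsilyloxy)-2-(dimethylamino)-1-methylcyclohex-3-ene-1-carbaldehyde
Conditions: trans-2,2-dimethyl-α,α,α′,α′-tetra(1-naphthyl)-1,3-dioxolane-4,5-dimethanol (20 mol %, the enantiomer that gives the (1R,2S)-adduct), toluene, −80 °C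
Reagents that add atoms: none
Why: Hydrogen-bond-catalysed enantioselective Diels–Alder reaction of an aminosiloxydiene with an α-substituted acrolein, in which the chiral diol shields one face of the bound aldehyde and so sets the quaternary carbon C4, while the endo rule places CHO and NMe2 cis.

Step 2
Reactants: 3 endo adduct
Product: 5 (R)-4-(hydroxymethyl)-4-methylcyclohex-2-en-1-one, via amino alcohol 4 (not isolated)
Conditions: LiAlH4, Et2O, −78 °C to rt; then HF (aq.), MeCN, rt
Reagents that add atoms: none
Why: Hydride reduction of the aldehyde leaves the silyl enol ether intact, and HF then desilylates it and triggers E1cB loss of dimethylamine to give the enone without touching C4.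

Step 3
Reactants: 5 (R)-4-(hydroxymethyl)-4-methylcyclohex-2-en-1-one; 6 acetylene
Product: 7 cis-fused cyclobutene, 5-(hydroxymethyl)-5-methylbicyclo[4.2.0]oct-7-en-2-one (drawn with the cyclobutene on the face of CH2OH)
Conditions: hν (Hg lamp, Pyrex), acetylene-saturated CH2Cl2, −40 °C
Reagents that add atoms: none
Why: Enone–alkyne [2+2] photocycloaddition gives the cis-fused cyclobutene, and its facial outcome is of no consequence because C5 and C10 both become epimerisable in step 4.

Step 4
Reactants: 7 cis-fused cyclobutene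
Product: 9 keto acetal (ring A ketone at C1, cis-fused C19–O–C6 tetrahydrofuran with exo OMe on C6, Z-hydroxymethylene C20 on C10), via lactol enol 8 (not isolated)
Conditions: O3, CH2Cl2–MeOH, −78 °C; Me2S; Et3N (0.1 equiv), rt; then pyridinium p-toluenesulfonate (cat.), MeOH, rt
Reagents that add atoms: ozone [O-][O+]=O; methanol CO
Why: Ozonolysis of the cyclobutene gives the 1,4-dialdehyde, whose C20 formyl group rests as the chelated enol while C5 equilibrates so that the C19 hydroxyl can close on C6, and acid-catalysed acetalisation then fixes the cis-fused tetrahydrofuran as its exo methyl acetal.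

Step 5
Reactants: 9 keto acetal; 10 methyl acrylate
Product: 11 keto aldehyde ester (C10 quaternary, CHO = C20 cis to C6, CH2CH2CO2Me = C9–C8–C7 trans to C6)
Conditions: 10 (3 equiv), 1,8-diazabicyclo[5.4.0]undec-7-ene (DBU, 0.1 equiv), MeCN, 0 °C to rt
Reagents that add atoms: none
Why: Base-catalysed Michael addition of the 2-formyl ketone builds the quaternary carbon C10, the acrylate approaching the planar enolate anti to the neighbouring C6 acetal so that C9 ends trans and C20 cis to C6.

Step 6
Reactants: 11 keto aldehyde ester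
Product: 13 hydroxy spiro-lactone (7,20-lactone, 1-OH trans to C20), via diol ester 12 (not isolated)
Conditions: Me4NBH(OAc)3 (5 equiv), MeCN–AcOH, −30 to 0 °C; work-up; then DBU (0.2 equiv), toluene, 60 °C
Reagents that add atoms: none
Why: Evans–Saksena reduction, in which the aldehyde is reduced first and the boron-bound C20 alkoxide then delivers hydride to the C1 ketone from its own face, putting O1 trans to C20, after which the primary alcohol lactonises onto C7.

Step 7
Reactants: 13 hydroxy spiro-lactone
Product: 14 C1 triethylsilyl ether of 13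
Conditions: Et3SiCl, imidazole, 4-(dimethylamino)pyridine (cat.), DMF, 40 °C
Reagents that add atoms: chlorotriethylsilane CC[Si](Cl)(CC)CC
Why: Imidazole-promoted silylation masks the only free hydroxyl under non-acidic conditions that leave the methyl acetal and the lactone untouched.

Step 8
Reactants: 14 silyl ether
Product: 15 C8 phenylselenide (C8 epimers)
Conditions: LiN(iPr)2, THF, −78 °C; PhSeBr
Reagents that add atoms: phenylselenyl bromide Br[Se]c1ccccc1
Why: α-Selenenylation of the lactone enolate, the only enolisable site, gives a C8 centre that needs no control because step 11 removes it.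

Step 9
Reactants: 16 methyl vinyl ketone
Product: 18 3-bromobut-3-en-2-one, via dibromide 17 (not isolated)
Conditions: Br2, CH2Cl2, 0 °C; then Et3N, 0 °C
Reagents that add atoms: bromine BrBr
Why: Bromine addition to the enone followed by E1cB loss of HBr (acidic C3 hydrogen, C4 bromide) gives the α-bromo enone.

Step 10
Reactants: 15 C8 phenylselenide; 18 3-bromobut-3-en-2-one
Product: 19 Michael adduct (C8 bears SePh and CH2–CHBr–COCH3; C8 and C13 epimers)
Conditions: LiN(iPr)2, THF, −78 °C; 18; AcOH quench at −78 °C
Reagents that add atoms: none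
Why: Michael addition of the soft selenium-stabilised lactone enolate to the α-bromo enone forms C8–C14, and the bromo enolate can only be protonated because C8 no longer carries a hydrogen, the new centres being erased in steps 11 and 13.

Step 11
Reactants: 19 Michael adduct
Product: 21 unsaturated spiro-lactone (C8=C9) with a 2-bromo-3-oxobutyl chain on C8 (C13 epimers), via selenoxide 20 (not isolated)
Conditions: H2O2 (30 % aq.), CH2Cl2, 0 °C to rt
Reagents that add atoms: none
Why: Selenoxide syn-elimination, which in six-membered lactones favours the endocyclic C8=C9 alkene over the exocyclic one.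

Step 12
Reactants: 22 tetrahydrofuran
Product: 24 tert-butyldimethyl(vinyloxy)silane, via lithium ethenolate 23 (not isolated)
Conditions: n-BuLi, THF, 25 °C; then t-BuMe2SiCl, 0 °C to rt
Reagents that add atoms: tert-butyldimethylsilyl chloride C[Si](C)(Cl)C(C)(C)C
Why: α-Lithiation of tetrahydrofuran and [3+2] cycloreversion give the lithium enolate of acetaldehyde, which is O-silylated.

Step 13
Reactants: 21 unsaturated spiro-lactone bromo ketone; 24 tert-butyldimethyl(vinyloxy)silane
Product: 28 ring A/B/C lactone (11-OSiMe2t-Bu cis to C10, 9-H trans to O11, equatorial acetyl on C13 trans to C10, C8 epimers), via silyloxy radical 25 (not isolated), via C8 radical 26 (not isolated), via C13 epimer mixture 27 (not isolated)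
Conditions: 24 (10 equiv), Bu3SnH (1.3 equiv) + 2,2′-azobis(isobutyronitrile) (0.2 equiv) by syringe pump, benzene (0.02 M), 80 °C; then DBU (0.3 equiv), CH2Cl2, rt
Reagents that add atoms: none
Why: Bu3Sn• abstracts bromine from 21 to give the electrophilic α-keto radical at C13, which cannot reach its own alkene (3-exo or 4-endo only) and adds to the CH2 terminus (C12) of the electron-rich vinyl ether 24; the nucleophilic α-silyloxy radical 25 at C11 then attacks C9, the β-carbon of the unsaturated lactone, and the tertiary α-lactone radical 26 takes hydrogen from Bu3SnH. The closest known reaction type is the tin hydride mediated radical addition–cyclisation (radical [4+2] annulation) of α-halo carbonyl compounds with enol ethers or vinyl esters, and the ring-closing event mirrors SmI2 ketyl–olefin closures onto α-substituted unsaturated lactones. Ring C closes in the 6-endo-trig mode, preferred over 5-exo because C8 is fully substituted and is the electron-rich end of the acceptor. C9 is set by attack on the alkene face flanked only by the equatorial hydrogen on C1, the other face being screened by the C6 acetal on C5; C11 is set in the chair-like transition state, where the radical should follow the known 1,2-cis preference of 1-substituted hexenyl-type radicals and keep its silyloxy group away from C1 and its silyl ether, so that O11 ends cis to C10. C13 is formed without control and is then converged by DBU to the equatorial acetyl epimer (trans to C10), while C8 stays a mixture that step 14 erases. The step needs three radicals to react in a fixed order, which the alternating polarity of 21 and 24 secures, while vinyl ethers do not homopropagate and slow addition of Bu3SnH keeps direct reduction of the C13 and C11 radicals behind C–C bond formation.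

Step 14
Reactants: 28 ring A/B/C lactone
Product: 30 tetracyclic 16-ketone (bicyclo[3.2.1]octan-6-one, C8 quaternary, C15 = CH2), via dilithium bis-enolate 29 (not isolated)
Conditions: LiN(iPr)2 (2.6 equiv), THF, −78 °C; Fe(acac)3 (2.4 equiv), −78 °C to rt
Reagents that add atoms: none
Why: Intramolecular oxidative heterocoupling of the lactone enolate and the kinetic methyl ketone enolate forms C8–C15, and because the two-carbon bridge can span C8 and C13 only on the face that carries the acetyl group, C13 dictates the configuration of the quaternary carbon C8.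

Step 15
Reactants: 30 tetracyclic 16-ketone
Product: 31 16-methylene compound (C16=C17)
Conditions: Ph3PCH3Br, KOtBu, THF, 0 to 45 °C
Reagents that add atoms: methyltriphenylphosphonium bromide C[P+](c1ccccc1)(c1ccccc1)c1ccccc1.[Br-]
Why: Wittig methylenation converts the accessible C16 ketone into the exocyclic alkene, and the lactone is inert to the ylide.

Step 16
Reactants: 31 16-methylene compound
Product: 32 allylic alcohol (15-OH, C15 configuration open)
Conditions: SeO2 (0.5 equiv), t-BuOOH (3 equiv), CH2Cl2, 0 °C to rt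
Reagents that add atoms: selenium dioxide O=[Se]=O; tert-butyl hydroperoxide CC(C)(C)OO
Why: Riley-type allylic hydroxylation (ene reaction, then [2,3]-shift) attacks C15, the only allylic CH2 because C13 is a bridgehead, and the new centre is erased in step 17.

Step 17
Reactants: 32 allylic alcohol
Product: 33 protected enone (15-one, 16-methylene)
Conditions: Dess–Martin periodinane, CH2Cl2, 0 °C to rt
Reagents that add atoms: none
Why: Dess–Martin oxidation of the only free hydroxyl gives the α-methylene cyclopentanone under near-neutral conditions that spare silyl ethers and acetal.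

Step 18
Reactants: 33 protected enone
Product: 34 lactol triol (1-OH, 11-OH, C6 lactol as anomers)
Conditions: HCl (2 M aq.)–THF, 35 °C
Reagents that add atoms: water O
Why: Acid-catalysed solvolysis cleaves both silyl ethers and hydrolyses the methyl acetal to the lactol in one operation, and no stereocentre other than the anomeric C6 is affected.

Step 19
Reactants: 34 lactol triol
Product: 35 target
Conditions: Ac2O (1.1 equiv), pyridine, CH2Cl2, −20 °C
Reagents that add atoms: acetic anhydride CC(=O)OC(C)=O
Why: Selective O-acylation of the lactol hydroxyl, the most acidic and least hindered one, through its exo anomer (trans to C10) sets C6, while the axial neopentyl 1-OH and the 11-OH next to C10 react more slowly.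

Compound list
1 | methacrolein | C=C(C)C=O | starting material
2 | (E)-1-(dimethylamino)-3-(tert-butyldimethylsilyloxy)buta-1,3-diene | CN(C)/C=C/C(=C)O[Si](C)(C)C(C)(C)C | starting material
3 | endo adduct, (1R,2S)-4-(tert-butyldimethylsilyloxy)-2-(dimethylamino)-1-methylcyclohex-3-ene-1-carbaldehyde | O=C[C@]1(C)CCC(O[Si](C)(C)C(C)(C)C)=C[C@@H]1N(C)C | intermediate
4 | amino alcohol (CHO of 3 reduced to CH2OH) | OC[C@]1(C)CCC(O[Si](C)(C)C(C)(C)C)=C[C@@H]1N(C)C | intermediate
5 | (R)-4-(hydroxymethyl)-4-methylcyclohex-2-en-1-one | O=C1C=C[C@](C)(CO)CC1 | intermediate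
6 | acetylene | C#C | starting material
7 | cis-fused cyclobutene, 5-(hydroxymethyl)-5-methylbicyclo[4.2.0]oct-7-en-2-one | O=C1CC[C@@](C)(CO)[C@H]2C=C[C@@H]12 | intermediate
8 | lactol enol (C6 lactol with O19, hydroxymethylene C20 on C10, anomers) | O=C1CC[C@@]2(C)COC(O)[C@H]2/C1=C/O | intermediate
9 | keto acetal (exo methyl acetal at C6, Z-hydroxymethylene at C10) | O=C1CC[C@@]2(C)CO[C@H](OC)[C@H]2/C1=C/O | intermediate
10 | methyl acrylate | C=CC(=O)OC | starting material
11 | keto aldehyde ester with quaternary C10 | COC(=O)CC[C@]1(C=O)C(=O)CC[C@@]2(C)CO[C@H](OC)[C@H]21 | intermediate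
12 | diol ester (20-OH, 1-OH trans to C20) | COC(=O)CC[C@]1(CO)[C@H](O)CC[C@@]2(C)CO[C@H](OC)[C@H]21 | intermediate
13 | hydroxy spiro-lactone | O=C1CC[C@]2(CO1)[C@H](O)CC[C@@]3(C)CO[C@H](OC)[C@H]32 | intermediate
14 | C1 triethylsilyl ether of 13 | O=C1CC[C@]2(CO1)[C@H](O[Si](CC)(CC)CC)CC[C@@]3(C)CO[C@H](OC)[C@H]32 | intermediate
15 | C8 phenylselenide (C8 epimers) | O=C1C([Se]c4ccccc4)C[C@]2(CO1)[C@H](O[Si](CC)(CC)CC)CC[C@@]3(C)CO[C@H](OC)[C@H]32 | intermediate
16 | methyl vinyl ketone | C=CC(C)=O | starting material
17 | 3,4-dibromobutan-2-one | CC(=O)C(Br)CBr | intermediate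
18 | 3-bromobut-3-en-2-one | CC(=O)C(Br)=C | intermediate
19 | Michael adduct (C8 and C13 epimers) | O=C1C(CC(Br)C(C)=O)([Se]c4ccccc4)C[C@]2(CO1)[C@H](O[Si](CC)(CC)CC)CC[C@@]3(C)CO[C@H](OC)[C@H]32 | intermediate
20 | selenoxide of 19 | O=C1C(CC(Br)C(C)=O)([Se](=O)c4ccccc4)C[C@]2(CO1)[C@H](O[Si](CC)(CC)CC)CC[C@@]3(C)CO[C@H](OC)[C@H]32 | intermediate
21 | unsaturated spiro-lactone bromo ketone (C13 epimers) | O=C1C(CC(Br)C(C)=O)=C[C@]2(CO1)[C@H](O[Si](CC)(CC)CC)CC[C@@]3(C)CO[C@H](OC)[C@H]32 | intermediate
22 | tetrahydrofuran | C1CCOC1 | starting material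
23 | lithium ethenolate | [Li+].[O-]C=C | intermediate
24 | tert-butyldimethyl(vinyloxy)silane | C=CO[Si](C)(C)C(C)(C)C | intermediate
25 | α-silyloxy radical at C11 (C12–C13 formed) | O=C1C(CC(C[CH]O[Si](C)(C)C(C)(C)C)C(C)=O)=C[C@]2(CO1)[C@H](O[Si](CC)(CC)CC)CC[C@@]3(C)CO[C@H](OC)[C@H]32 | intermediate
26 | cyclised tertiary radical at C8 | CC(=O)C1C[C@@H](O[Si](C)(C)C(C)(C)C)[C@H]2[C@]3(COC(=O)[C]2C1)[C@H](O[Si](CC)(CC)CC)CC[C@@]4(C)CO[C@H](OC)[C@H]43 | intermediate
27 | annulation product as C13 epimer mixture | CC(=O)C1C[C@@H](O[Si](C)(C)C(C)(C)C)[C@H]2[C@]3(COC(=O)C2C1)[C@H](O[Si](CC)(CC)CC)CC[C@@]4(C)CO[C@H](OC)[C@H]43 | intermediate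
28 | ring A/B/C lactone with equatorial C13 acetyl (C8 epimers) | CC(=O)[C@@H]1C[C@@H](O[Si](C)(C)C(C)(C)C)[C@H]2[C@]3(COC(=O)C2C1)[C@H](O[Si](CC)(CC)CC)CC[C@@]4(C)CO[C@H](OC)[C@H]43 | intermediate
29 | dilithium bis-enolate of 28 | [Li+].[Li+].[O-]C(=C)[C@@H]1C[C@@H](O[Si](C)(C)C(C)(C)C)[C@H]2[C@]3(COC([O-])=C2C1)[C@H](O[Si](CC)(CC)CC)CC[C@@]4(C)CO[C@H](OC)[C@H]43 | intermediate
30 | tetracyclic 16-ketone | O=C1C[C@]23C[C@H]1C[C@@H](O[Si](C)(C)C(C)(C)C)[C@H]2[C@]1(COC3=O)[C@H](O[Si](CC)(CC)CC)CC[C@@]2(C)CO[C@H](OC)[C@H]21 | intermediate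
31 | 16-methylene compound | C=C1C[C@]23C[C@H]1C[C@@H](O[Si](C)(C)C(C)(C)C)[C@H]2[C@]1(COC3=O)[C@H](O[Si](CC)(CC)CC)CC[C@@]2(C)CO[C@H](OC)[C@H]21 | intermediate
32 | 15-hydroxy-16-methylene compound (C15 open) | C=C1C(O)[C@]23C[C@H]1C[C@@H](O[Si](C)(C)C(C)(C)C)[C@H]2[C@]1(COC3=O)[C@H](O[Si](CC)(CC)CC)CC[C@@]2(C)CO[C@H](OC)[C@H]21 | intermediate
33 | protected enone | C=C1C(=O)[C@]23C[C@H]1C[C@@H](O[Si](C)(C)C(C)(C)C)[C@H]2[C@]1(COC3=O)[C@H](O[Si](CC)(CC)CC)CC[C@@]2(C)CO[C@H](OC)[C@H]21 | intermediate
34 | lactol triol (C6 anomers) | C=C1C(=O)[C@]23C[C@H]1C[C@@H](O)[C@H]2[C@]1(COC3=O)[C@H](O)CC[C@@]2(C)COC(O)[C@H]21 | intermediate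
35 | target | C=C1C(=O)[C@]23C[C@H]1C[C@@H](O)[C@H]2[C@]1(COC3=O)[C@H](O)CC[C@@]2(C)CO[C@H](OC(C)=O)[C@H]21 | target

Total step count: 19. Longest linear sequence: 17 (steps 1–8, 10, 11, 13–19).

Steps most likely to fail

1. Step 13. Premature reduction of the C13 or C11 radical, sluggish closure onto the neopentyl C9, or poor facial selectivity at C11 may erode the annulation. The fallback sets out from 21, returns at 28, and makes the two bonds in separate, chelation-controlled operations.
   - Keck allylation of 21 (allyltributylstannane, 2,2′-azobis(isobutyronitrile), benzene, 80 °C) gives the allyl ketone F1.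
   - Selective ozonolysis of its terminal alkene (O3, then Me2S) gives the aldehyde F2.
   - A SmI2, LiBr, t-BuOH ketyl–olefin cyclisation, in which samarium bridges the ketyl oxygen and the lactone carbonyl, gives the C11 alcohol F3.
   - Silylation (t-BuMe2SiCl, imidazole, DMF) followed by DBU equilibration gives 28.

2. Step 14. Slow deprotonation at the hindered C8, scrambling of the kinetic ketone enolate, or intermolecular dimerisation may defeat the oxidative coupling. The fallback sets out from 28, returns at 33, and closes ring D at C15–C16 instead.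
   - The methyl ketone is masked in situ as its kinetic trimethylsilyl enol ether (LiN(iPr)2, Me3SiCl).
   - A second deprotonation and gaseous formaldehyde, with acidic work-up, give the C8 hydroxymethyl lactone F4.
   - Dess–Martin oxidation gives the keto aldehyde F5.
   - SmI2 pinacol cyclisation gives the 15,16-diol F6.
   - Dess–Martin oxidation of the secondary alcohol gives the α-ketol F7.
   - Dehydration (SOCl2, pyridine) can only form the exocyclic alkene and gives 33.

3. Step 10. 1,2-Addition, bromine transfer from 18 to the enolate, or polymerisation of 18 may compete with the Michael addition. The fallback sets out from 15 and returns at 28.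
   - Aldol reaction of the enolate of 15 with gaseous formaldehyde gives the hydroxymethyl selenide F8.
   - H2O2 oxidation eliminates away from the oxygen-bearing carbon to give the allylic alcohol F9.
   - An Appel reaction (CBr4, PPh3) gives the allylic bromide F10.
   - C-alkylation of 3-chloropentane-2,4-dione (K2CO3, acetone) gives the tertiary chloride F11.
   - The tin hydride conditions of step 13 with 24 give the diacetyl annulation product F12.
   - K2CO3 in MeOH removes one acetyl group by retro-Claisen cleavage and equilibrates C13 to give 28.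

Further compounds
F1 | step 13 | allyl ketone (C13 allylated, C13 epimers) | O=C1C(CC(CC=C)C(C)=O)=C[C@]2(CO1)[C@H](O[Si](CC)(CC)CC)CC[C@@]3(C)CO[C@H](OC)[C@H]32
F2 | step 13 | keto aldehyde with C11 as CHO | O=C1C(CC(CC=O)C(C)=O)=C[C@]2(CO1)[C@H](O[Si](CC)(CC)CC)CC[C@@]3(C)CO[C@H](OC)[C@H]32
F3 | step 13 | C11 alcohol from ketyl–olefin closure | CC(=O)C1C[C@@H](O)[C@H]2[C@]3(COC(=O)C2C1)[C@H](O[Si](CC)(CC)CC)CC[C@@]4(C)CO[C@H](OC)[C@H]43
F4 | step 14 | C8 hydroxymethyl lactone (C15 = CH2OH, cis to the acetyl group) | CC(=O)[C@@H]1C[C@@H](O[Si](C)(C)C(C)(C)C)[C@H]2[C@]3(COC(=O)[C@@]2(CO)C1)[C@H](O[Si](CC)(CC)CC)CC[C@@]4(C)CO[C@H](OC)[C@H]43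
F5 | step 14 | C8 formyl lactone (C15 = CHO) | CC(=O)[C@@H]1C[C@@H](O[Si](C)(C)C(C)(C)C)[C@H]2[C@]3(COC(=O)[C@@]2(C=O)C1)[C@H](O[Si](CC)(CC)CC)CC[C@@]4(C)CO[C@H](OC)[C@H]43
F6 | step 14 | 15,16-diol from pinacol closure (C15, C16 open) | CC1(O)C(O)[C@]23C[C@H]1C[C@@H](O[Si](C)(C)C(C)(C)C)[C@H]2[C@]1(COC3=O)[C@H](O[Si](CC)(CC)CC)CC[C@@]2(C)CO[C@H](OC)[C@H]21
F7 | step 14 | 16-hydroxy-15-ketone | CC1(O)C(=O)[C@]23C[C@H]1C[C@@H](O[Si](C)(C)C(C)(C)C)[C@H]2[C@]1(COC3=O)[C@H](O[Si](CC)(CC)CC)CC[C@@]2(C)CO[C@H](OC)[C@H]21
F8 | step 10 | C8 hydroxymethyl selenide | O=C1C(CO)([Se]c4ccccc4)C[C@]2(CO1)[C@H](O[Si](CC)(CC)CC)CC[C@@]3(C)CO[C@H](OC)[C@H]32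
F9 | step 10 | allylic alcohol (C8=C9, C14 = CH2OH) | O=C1C(CO)=C[C@]2(CO1)[C@H](O[Si](CC)(CC)CC)CC[C@@]3(C)CO[C@H](OC)[C@H]32
F10 | step 10 | allylic bromide | O=C1C(CBr)=C[C@]2(CO1)[C@H](O[Si](CC)(CC)CC)CC[C@@]3(C)CO[C@H](OC)[C@H]32
F11 | step 10 | tertiary chloride, C13 bearing Cl and two acetyl groups | O=C1C(CC(Cl)(C(C)=O)C(C)=O)=C[C@]2(CO1)[C@H](O[Si](CC)(CC)CC)CC[C@@]3(C)CO[C@H](OC)[C@H]32
F12 | step 10 | diacetyl annulation product | CC(=O)C1(C(C)=O)C[C@@H](O[Si](C)(C)C(C)(C)C)[C@H]2[C@]3(COC(=O)C2C1)[C@H](O[Si](CC)(CC)CC)CC[C@@]4(C)CO[C@H](OC)[C@H]43
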